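**Retrosynthetic overview**
1. Target 23 ⇐ tert-butyl ester 22 ⇐ spiro-oxirane lactone 15 + dienoic acid 21: carboxylate opening of the oxirane at its CH2 gives the side-chain ester C–O bond and the C-9 tertiary alcohol together.
2. 15 ⇐ acid 13 + Bu3SnCH2I, a one-carbon [6+1] annulation: O-alkylation of the C-9a carboxylate, then ring B (the seven-membered lactone) closes by Stille coupling between the O–CH2 carbon C-3 and the vinylic carbon C-4 of a (Z)-α-bromoacrylate.
3. Enabling feature: C-3 of ring B is a CH2 bonded only to the lactone oxygen O-2 and to the sp2 carbon C-4 that carries CO2H, and the carboxyl (C-9a) and alkenyl (C-5a) arms are trans-diequatorial on chair ring A, so a C1 ambiphile can bridge O-2 and C-4.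
4. 13 and 21 both ⇐ one silyl enol ether 6 (Mukaiyama hydroxymethylation for ring A, enolate triflation for ring C, then ozonolysis and bromo-Wittig olefination in each branch); 6 ⇐ (R)-cryptone 4 by trans-selective copper-catalysed vinyl addition with silyl trapping; 4 ⇐ 3-methylbutanal + methyl vinyl ketone.
5. Ring order: ring A (step 2), oxirane (step 6), ring B (step 11); ring C is a second copy of the cryptone ring (steps 12–16).

Key step: step 11

Remark: the bicyclic core is numbered as a 2-benzoxepine (C-1 lactone C=O, O-2, C-3 H2, C-4, C-5, C-5a, C-6 to C-9, C-9a); (iodomethyl)tributylstannane, (tributylstannyl)methanol, the pyridyl triflimide and the two ester ylides are assumed to be purchasable.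

Step 1
Reactants: 1 3-methylbutanal; 2 but-3-en-2-one
Product: 3 (2R)-5-oxo-2-(propan-2-yl)hexanal
Conditions: (R)-α,α-diphenylprolinol trimethylsilyl ether (5 mol%), ethyl 3,4-dihydroxybenzoate (20 mol%), neat, 4 °C
Reagents that add atoms: none
Why: Enamine-catalysed asymmetric Michael addition: the diphenyl(silyloxy)methyl group of the (R)-catalyst shields one face of the E-enamine of 1, so 2 should add to the open face and set C-2 as R, by analogy with the usual sense of induction of this catalyst class.

Step 2
Reactants: 3 (2R)-5-oxo-2-(propan-2-yl)hexanal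
Product: 4 (4R)-4-(propan-2-yl)cyclohex-2-en-1-one, (R)-cryptone
Conditions: LiOH (0.1 equiv), iPrOH, 23 °C
Reagents that add atoms: none
Why: Intramolecular aldol condensation (6-enolexo) of the methyl ketone onto the aldehyde; the existing stereocentre becomes C-4 and the mild catalytic base should keep its epimerisation slower than ring closure.

Step 3
Reactants: 4 (R)-cryptone
Product: 6 trimethyl{[(3R,4R)-3-ethenyl-4-(propan-2-yl)cyclohex-1-en-1-yl]oxy}silane, via magnesium enolate 5 (not isolated)
Conditions: vinylmagnesium bromide, CuBr·SMe2 (10 mol%), THF, −78 to −40 °C; then TMSCl, Et3N, DMPU, −78 to 0 °C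
Reagents that add atoms: vinylmagnesium bromide, C=C[Mg]Br; chlorotrimethylsilane, C[Si](C)(C)Cl
Why: Copper-catalysed 1,4-addition of the vinyl Grignard reagent anti to the C-4 isopropyl group (3,4-trans), then O-silylation of the regiodefined enolate 5, which stores the enolate regiochemistry (double bond toward the vinyl-bearing carbon) in an isolable silyl enol ether that serves both halves of the target.

Step 4
Reactants: 6 silyl enol ether
Product: 7 (2R,3R,4R)-3-ethenyl-2-(hydroxymethyl)-4-(propan-2-yl)cyclohexan-1-one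
Conditions: aq. CH2O (37%, 10 equiv), Yb(OTf)3 (10 mol%), THF/H2O (4:1), 23 °C
Reagents that add atoms: formaldehyde, C=O
Why: Lewis-acid-catalysed Mukaiyama aldol reaction (hydroxymethylation of a silyl enol ether with aqueous formaldehyde under a water-tolerant lanthanide triflate); the enol ether fixes the site, formaldehyde should add to C-2 anti to the neighbouring vinyl group, and the resulting all-equatorial 2,3-trans-3,4-trans ketone is also the more stable C-2 epimer.

Step 5
Reactants: 7 hydroxymethyl ketone
Product: 8 (2R,3R,4R)-3-ethenyl-4-(propan-2-yl)-2-[(triethylsilyloxy)methyl]cyclohexan-1-one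
Conditions: TESCl, imidazole, CH2Cl2, 0 °C
Reagents that add atoms: chlorotriethylsilane, CC[Si](Cl)(CC)CC
Why: Imidazole-promoted silylation of the primary alcohol suppresses retro-aldol and dehydration of the β-hydroxy ketone and masks the hydroxyl for the ylide step.

Step 6
Reactants: 8 silyloxymethyl ketone
Product: 9 triethyl{[(3S,4R,5R,6R)-5-ethenyl-6-(propan-2-yl)-1-oxaspiro[2.5]octan-4-yl]methoxy}silane
Conditions: Me3S+ I−, n-BuLi, THF, −10 °C; then 8, −10 to 0 °C
Reagents that add atoms: trimethylsulfonium iodide, C[S+](C)C.[I-]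
Why: Corey–Chaykovsky epoxidation: the unstabilised sulfonium ylide adds irreversibly along the axial trajectory of the all-equatorial chair, so the new CH2 should become axial and the oxygen equatorial (the C-9 configuration of the target), while the low temperature should keep β-elimination of the silyloxy group slow.

Step 7
Reactants: 9 vinyl spiro-oxirane
Product: 10 (3S,4R,5R,6R)-6-(propan-2-yl)-4-[(triethylsilyloxy)methyl]-1-oxaspiro[2.5]octane-5-carbaldehyde
Conditions: O3, CH2Cl2, −78 °C; then PPh3, −78 to 23 °C
Reagents that add atoms: ozone, [O-][O+]=O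
Why: Ozonolysis with reductive work-up cleaves the only alkene to the aldehyde; oxirane and silyl ether are inert to ozone and the α-stereocentre already has the stable equatorial configuration.

Step 8
Reactants: 10 aldehyde
Product: 11 tert-butyl (2Z)-2-bromo-3-{(3S,4R,5R,6R)-6-(propan-2-yl)-4-[(triethylsilyloxy)methyl]-1-oxaspiro[2.5]octan-5-yl}prop-2-enoate
Conditions: Ph3P=CHCO2tBu, NBS, CH2Cl2, −20 °C; then 10, 23 °C
Reagents that add atoms: tert-butyl (triphenyl-λ5-phosphanylidene)acetate, CC(C)(C)OC(=O)C=P(c1ccccc1)(c1ccccc1)c1ccccc1; N-bromosuccinimide, O=C1CCC(=O)N1Br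
Why: Wittig reaction of the ester-stabilised α-bromo ylide (made in the flask by bromination of the ylide) with the aldehyde, which should give mainly the Z bromoacrylate (ester trans to the ring, bromine cis) as is usual for stabilised ylides.

Step 9
Reactants: 11 silyl ether
Product: 12 tert-butyl (2Z)-2-bromo-3-[(3S,4R,5R,6R)-4-(hydroxymethyl)-6-(propan-2-yl)-1-oxaspiro[2.5]octan-5-yl]prop-2-enoate
Conditions: TBAF, AcOH (1:1), THF, 0 °C
Reagents that add atoms: none
Why: Fluoride-mediated desilylation buffered with acetic acid, so that neither base-induced dehydrobromination of the vinyl bromide nor acid-induced opening of the oxirane should occur.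

Step 10
Reactants: 12 primary alcohol
Product: 13 (3S,4S,5R,6R)-5-[(1Z)-2-bromo-3-tert-butoxy-3-oxoprop-1-en-1-yl]-6-(propan-2-yl)-1-oxaspiro[2.5]octane-4-carboxylic acid
Conditions: TEMPO (10 mol%), NaClO2 (2 equiv), NaOCl (5 mol%), MeCN, phosphate buffer pH 6.7, 35 °C
Reagents that add atoms: sodium chlorite, [Na+].[O-]Cl=O
Why: TEMPO-catalysed oxidation with chlorite as terminal oxidant takes the primary alcohol through the aldehyde to the acid near neutral pH, where oxirane, bromoacrylate and tert-butyl ester should survive; opening of the oxirane by the neighbouring carboxylate would be a disfavoured 5-endo attack.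

Step 11
Reactants: 13 bromoacrylate acid
Product: 15 tert-butyl (5aS,6R,9S,9aS)-1-oxo-6-(propan-2-yl)-3,5a,6,7,8,9a-hexahydro-1H-spiro[2-benzoxepine-9,2′-oxirane]-4-carboxylate, via stannylmethyl ester 14 (not isolated)
Conditions: Cs2CO3 (1.0 equiv), Bu3SnCH2I (1.05 equiv), DMF, 23 °C; then DMF to 2 mM, Pd2(dba)3 (5 mol%), AsPh3 (20 mol%), CuI (20 mol%), 50 °C
Reagents that add atoms: (iodomethyl)tributylstannane, CCCC[Sn](CI)(CCCC)CCCC
Why: Proposed new method: the caesium carboxylate is alkylated by the iodide of Bu3SnCH2I (SN2) to give the (acyloxymethyl)stannane 14; zerovalent palladium then inserts into the C–Br bond of the (Z)-α-bromoacrylate, the oxygenated CH2 group is passed from tin through monovalent copper to palladium (helped by chelation of the ester carbonyl), and C(sp2)–C(sp3) reductive elimination forms the C-3–C-4 bond. The closest known reactions are the Stille hydroxymethylation of vinyl and aryl halides with Bu3SnCH2OH, copper-promoted couplings of α-acyloxy stannanes and ring-closing Stille couplings; a tethered (acyloxymethyl)stannane as the sp3 partner of a lactone-forming Stille closure is the new element. Ring B is closed as a seven-membered ring by reductive elimination from an eight-membered palladacycle, the C-4/C-5 alkene ending endocyclic. No stereocentre is created: the trans ring fusion is preset by the diequatorial carboxyl and alkenyl arms, and the alkene geometry follows from retention at the Z bromide, the only isomer whose CH2 terminus can reach. The step needs transfer of the oxygenated CH2 instead of butyl and cyclisation instead of oligomerisation; the α-oxygen with carbonyl chelation and the intramolecular setting should secure the first, high dilution and the 60° dihedral between the two arms the second. Oxirane, tert-butyl ester and the C-9a hydrogen should be untouched under these near-neutral conditions.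

Step 12
Reactants: 6 silyl enol ether
Product: 17 (3R,4R)-3-ethenyl-4-(propan-2-yl)cyclohex-1-en-1-yl trifluoromethanesulfonate, via lithium enolate 16 (not isolated)
Conditions: MeLi (1.05 equiv), THF, 0 °C; then N-(5-chloropyridin-2-yl)bis(trifluoromethanesulfonyl)imide, −78 to 0 °C
Reagents that add atoms: methyllithium (gives the lithium of 16), C[Li]; N-(5-chloropyridin-2-yl)-1,1,1-trifluoro-N-(trifluoromethanesulfonyl)methanesulfonamide, O=S(=O)(N(c1ccc(Cl)cn1)S(=O)(=O)C(F)(F)F)C(F)(F)F
Why: Methyllithium cleaves the Si–O bond of the trimethylsilyl enol ether to give the regiodefined lithium enolate 16 and volatile tetramethylsilane, and O-triflation by the pyridyl triflimide then fixes the ring double bond next to the vinyl-bearing carbon without enolate equilibration (enol triflate formation from a silyl enol ether).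

Step 13
Reactants: 17 vinyl enol triflate
Product: 18 (1R,6R)-6-(propan-2-yl)-3-(trifluoromethanesulfonyloxy)cyclohex-2-ene-1-carbaldehyde
Conditions: O3, CH2Cl2, −78 °C, Sudan red 7B as end-point indicator; then PPh3
Reagents that add atoms: ozone, [O-][O+]=O
Why: Ozonolysis with reductive work-up should be chemoselective for the monosubstituted vinyl group because the enol triflate double bond is strongly deactivated by the triflyloxy group.

Step 14
Reactants: 18 aldehyde
Product: 19 methyl (2Z)-2-bromo-3-[(1R,6R)-6-(propan-2-yl)-3-(trifluoromethanesulfonyloxy)cyclohex-2-en-1-yl]prop-2-enoate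
Conditions: Ph3P=CHCO2Me, NBS, CH2Cl2, −20 °C; then crude 18, 0 to 23 °C
Reagents that add atoms: methyl (triphenyl-λ5-phosphanylidene)acetate, COC(=O)C=P(c1ccccc1)(c1ccccc1)c1ccccc1; N-bromosuccinimide, O=C1CCC(=O)N1Br
Why: Wittig reaction with the α-bromo ylide made in the flask (as in step 8) under neutral conditions, so the β,γ-unsaturated aldehyde should neither epimerise nor shift its double bond; the Z bromoacrylate is expected.

Step 15
Reactants: 19 bromoacrylate enol triflate
Product: 20 methyl (2E)-2-(hydroxymethyl)-3-[(1R,6R)-3-(hydroxymethyl)-6-(propan-2-yl)cyclohex-2-en-1-yl]prop-2-enoate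
Conditions: Bu3SnCH2OH (2.5 equiv), Pd(PPh3)4 (10 mol%), LiCl (3 equiv), 1,4-dioxane, 90 °C
Reagents that add atoms: (tributylstannyl)methanol, CCCC[Sn](CO)(CCCC)CCCC
Why: Twofold Stille coupling with (tributylstannyl)methanol (hydroxymethyl transfers in preference to butyl): zerovalent palladium inserts into the vinyl triflate (chloride-assisted) and the α-bromoacrylate, and coupling with retention puts the new acrylate CH2OH cis to ring C (E ester).

Step 16
Reactants: 20 diol methyl ester
Product: 21 (2E)-2-(hydroxymethyl)-3-[(1R,6R)-3-(hydroxymethyl)-6-(propan-2-yl)cyclohex-2-en-1-yl]prop-2-enoic acid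
Conditions: LiOH, THF/H2O, 0 to 23 °C; then 1 M HCl to pH 3
Reagents that add atoms: lithium hydroxide, [Li+].[OH-]
Why: Saponification of the methyl ester at low temperature; the bis-allylic ring hydrogen should not be acidic enough for hydroxide to isomerise the skipped diene.

Step 17
Reactants: 15 spiro-oxirane lactone; 21 dienoic acid
Product: 22 tert-butyl (5aS,6R,9S,9aS)-9-hydroxy-9-({[(2E)-2-(hydroxymethyl)-3-[(1R,6R)-3-(hydroxymethyl)-6-(propan-2-yl)cyclohex-2-en-1-yl]prop-2-enoyl]oxy}methyl)-1-oxo-6-(propan-2-yl)-1,3,5a,6,7,8,9,9a-octahydro-2-benzoxepine-4-carboxylate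
Conditions: 21 (1.5 equiv), Cs2CO3 (0.3 equiv), DMF, 60 °C
Reagents that add atoms: none
Why: Carboxylate opening of the 2,2-disubstituted oxirane at its unsubstituted CH2 carbon (SN2) forms the ester and leaves the C-9 oxygen as the tertiary alcohol with the configuration set in step 6; the carboxylate of 21 is far more nucleophilic than its neutral hydroxyls, and the acid present keeps the tertiary alkoxide protonated.

Step 18
Reactants: 22 tert-butyl ester
Product: 23 target CNP0361406.2, (5aS,6R,9S,9aS)-9-hydroxy-9-({[(2E)-2-(hydroxymethyl)-3-[(1R,6R)-3-(hydroxymethyl)-6-(propan-2-yl)cyclohex-2-en-1-yl]prop-2-enoyl]oxy}methyl)-1-oxo-6-(propan-2-yl)-1,3,5a,6,7,8,9,9a-octahydro-2-benzoxepine-4-carboxylic acid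
Conditions: 85% aq. H3PO4 (5 equiv), toluene, 23 °C
Reagents that add atoms: none
Why: Acidolysis of the tert-butyl ester (alkyl–oxygen cleavage via the tert-butyl cation) with aqueous phosphoric acid, a mild acid that should leave the lactone, the side-chain ester, the allylic alcohols and the tertiary alcohol intact.

**Compound list**
1 | 3-methylbutanal | CC(C)CC=O | starting material
2 | but-3-en-2-one (methyl vinyl ketone) | CC(=O)C=C | starting material
3 | (2R)-5-oxo-2-(propan-2-yl)hexanal | CC(C)[C@H](C=O)CCC(C)=O | intermediate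
4 | (4R)-4-(propan-2-yl)cyclohex-2-en-1-one, (R)-cryptone | CC(C)[C@H]1CCC(=O)C=C1 | intermediate
5 | bromomagnesium (3R,4R)-3-ethenyl-4-(propan-2-yl)cyclohex-1-en-1-olate (not isolated) | C=C[C@H]1C=C(O[Mg]Br)CC[C@@H]1C(C)C | intermediate
6 | trimethyl{[(3R,4R)-3-ethenyl-4-(propan-2-yl)cyclohex-1-en-1-yl]oxy}silane | C=C[C@H]1C=C(O[Si](C)(C)C)CC[C@@H]1C(C)C | intermediate
7 | (2R,3R,4R)-3-ethenyl-2-(hydroxymethyl)-4-(propan-2-yl)cyclohexan-1-one | CC(C)[C@H]1CCC(=O)[C@@H](CO)[C@@H]1C=C | intermediate
8 | (2R,3R,4R)-3-ethenyl-4-(propan-2-yl)-2-[(triethylsilyloxy)methyl]cyclohexan-1-one | CC(C)[C@H]1CCC(=O)[C@@H](CO[Si](CC)(CC)CC)[C@@H]1C=C | intermediate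
9 | triethyl{[(3S,4R,5R,6R)-5-ethenyl-6-(propan-2-yl)-1-oxaspiro[2.5]octan-4-yl]methoxy}silane (oxirane CH2 axial, O equatorial) | CC(C)[C@H]1CC[C@@]2(CO2)[C@@H](CO[Si](CC)(CC)CC)[C@@H]1C=C | intermediate
10 | (3S,4R,5R,6R)-6-(propan-2-yl)-4-[(triethylsilyloxy)methyl]-1-oxaspiro[2.5]octane-5-carbaldehyde | CC(C)[C@H]1CC[C@@]2(CO2)[C@@H](CO[Si](CC)(CC)CC)[C@@H]1C=O | intermediate
11 | tert-butyl (2Z)-2-bromo-3-{(3S,4R,5R,6R)-6-(propan-2-yl)-4-[(triethylsilyloxy)methyl]-1-oxaspiro[2.5]octan-5-yl}prop-2-enoate | CC(C)[C@H]1CC[C@@]2(CO2)[C@@H](CO[Si](CC)(CC)CC)[C@@H]1/C=C(\Br)C(=O)OC(C)(C)C | intermediate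
12 | tert-butyl (2Z)-2-bromo-3-[(3S,4R,5R,6R)-4-(hydroxymethyl)-6-(propan-2-yl)-1-oxaspiro[2.5]octan-5-yl]prop-2-enoate | CC(C)[C@H]1CC[C@@]2(CO2)[C@@H](CO)[C@@H]1/C=C(\Br)C(=O)OC(C)(C)C | intermediate
13 | (3S,4S,5R,6R)-5-[(1Z)-2-bromo-3-tert-butoxy-3-oxoprop-1-en-1-yl]-6-(propan-2-yl)-1-oxaspiro[2.5]octane-4-carboxylic acid | CC(C)[C@H]1CC[C@@]2(CO2)[C@@H](C(=O)O)[C@@H]1/C=C(\Br)C(=O)OC(C)(C)C | intermediate
14 | (tributylstannyl)methyl (3S,4S,5R,6R)-5-[(1Z)-2-bromo-3-tert-butoxy-3-oxoprop-1-en-1-yl]-6-(propan-2-yl)-1-oxaspiro[2.5]octane-4-carboxylate (not isolated) | CC(C)[C@H]1CC[C@@]2(CO2)[C@@H](C(=O)OC[Sn](CCCC)(CCCC)CCCC)[C@@H]1/C=C(\Br)C(=O)OC(C)(C)C | intermediate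
15 | tert-butyl (5aS,6R,9S,9aS)-1-oxo-6-(propan-2-yl)-3,5a,6,7,8,9a-hexahydro-1H-spiro[2-benzoxepine-9,2′-oxirane]-4-carboxylate (trans-fused rings A and B) | CC(C)[C@H]1CC[C@@]3(CO3)[C@H]2C(=O)OCC(C(=O)OC(C)(C)C)=C[C@H]12 | intermediate
16 | lithium (3R,4R)-3-ethenyl-4-(propan-2-yl)cyclohex-1-en-1-olate (not isolated) | C=C[C@H]1C=C(O[Li])CC[C@@H]1C(C)C | intermediate
17 | (3R,4R)-3-ethenyl-4-(propan-2-yl)cyclohex-1-en-1-yl trifluoromethanesulfonate | C=C[C@H]1C=C(OS(=O)(=O)C(F)(F)F)CC[C@@H]1C(C)C | intermediate
18 | (1R,6R)-6-(propan-2-yl)-3-(trifluoromethanesulfonyloxy)cyclohex-2-ene-1-carbaldehyde | O=C[C@H]1C=C(OS(=O)(=O)C(F)(F)F)CC[C@@H]1C(C)C | intermediate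
19 | methyl (2Z)-2-bromo-3-[(1R,6R)-6-(propan-2-yl)-3-(trifluoromethanesulfonyloxy)cyclohex-2-en-1-yl]prop-2-enoate | COC(=O)/C(Br)=C/[C@H]1C=C(OS(=O)(=O)C(F)(F)F)CC[C@@H]1C(C)C | intermediate
20 | methyl (2E)-2-(hydroxymethyl)-3-[(1R,6R)-3-(hydroxymethyl)-6-(propan-2-yl)cyclohex-2-en-1-yl]prop-2-enoate | COC(=O)/C(CO)=C/[C@H]1C=C(CO)CC[C@@H]1C(C)C | intermediate
21 | (2E)-2-(hydroxymethyl)-3-[(1R,6R)-3-(hydroxymethyl)-6-(propan-2-yl)cyclohex-2-en-1-yl]prop-2-enoic acid | OC(=O)/C(CO)=C/[C@H]1C=C(CO)CC[C@@H]1C(C)C | intermediate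
22 | tert-butyl ester of the target (name in step 17) | CC(C)[C@H]1CC[C@@](O)(COC(=O)/C(=C/[C@H]2C=C(CO)CC[C@@H]2C(C)C)CO)[C@H]2C(=O)OCC(C(=O)OC(C)(C)C)=C[C@H]12 | intermediate
23 | CNP0361406.2 (name in step 18) | CC(C)[C@H]1CC[C@@](O)(COC(=O)/C(=C/[C@H]2C=C(CO)CC[C@@H]2C(C)C)CO)[C@H]2C(=O)OCC(C(=O)O)=C[C@H]12 | target

**Step count**
Total steps: 18. Longest linear sequence: 13 steps (steps 1–11, 17, 18); the acid 21 branch is steps 1–3, 12–16.

**Steps most likely to fail**

Step 11. The transfer of the sp3 CH2 group from tin may be too slow, so that butyl transfer, protodestannylation, reduction of the C–Br bond or intermolecular coupling take over. The fallback uses known chemistry and sets out from 13. Intermolecular Stille hydroxymethylation with (tributylstannyl)methanol (Pd(PPh3)4, 1,4-dioxane, 90 °C, the reaction type of step 15) would form the same CH2–C-4 bond and give (3S,4S,5S,6R)-5-[(1E)-3-tert-butoxy-2-(hydroxymethyl)-3-oxoprop-1-en-1-yl]-6-(propan-2-yl)-1-oxaspiro[2.5]octane-4-carboxylic acid F1. Ring B would then be closed by lactonisation of this hydroxy acid with 2-methyl-6-nitrobenzoic anhydride and DMAP at high dilution, helped by the cis arrangement of CH2OH and ring A on the alkene. This returns to the route at 15.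

Step 17. Attack at the hindered axial CH2 of the oxirane may be slow, so that base-induced β-elimination (oxirane opening from the C-9a enolate) or attack of the carboxylate on the allylic lactone CH2 compete. The fallback changes the order of events and sets out from 14, isolated after the alkylation half of step 11. The oxirane of 14 would be opened with 21 (Cs2CO3 0.3 equiv, DMF, 60 °C) while ring B does not yet exist, giving the ring-B-seco hydroxy diester (tributylstannyl)methyl ester F2, which carries the C-9 tertiary alcohol, the side-chain ester and the (Z)-α-bromoacrylate. Ring closure of F2 under the palladium/copper conditions of step 11, which tolerate free hydroxyls, comes back to the route at 22.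

Step 4. In the aqueous medium, hydrolysis of the silyl enol ether to the unfunctionalised ketone may outrun the aldol addition, or the β-hydroxy ketone may dehydrate to the α-methylene ketone under Lewis acid. The fallback sets out from 6 and replaces the Mukaiyama reaction by an anhydrous metal enolate aldol addition. Cleavage of 6 with MeLi in THF at 0 °C would give the lithium enolate 16, which would be treated at −78 °C with monomeric formaldehyde gas (from cracked paraformaldehyde) and quenched cold with aqueous NH4Cl. This comes back to the route at 7.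

Further compounds
F1 | step 11 | (3S,4S,5S,6R)-5-[(1E)-3-tert-butoxy-2-(hydroxymethyl)-3-oxoprop-1-en-1-yl]-6-(propan-2-yl)-1-oxaspiro[2.5]octane-4-carboxylic acid | CC(C)[C@H]1CC[C@@]2(CO2)[C@@H](C(=O)O)[C@@H]1/C=C(\CO)C(=O)OC(C)(C)C
F2 | step 17 | ring-B-seco hydroxy diester from 14 and 21, (tributylstannyl)methyl ester with (Z)-α-bromoacrylate | CC(C)[C@H]1CC[C@@](O)(COC(=O)/C(=C/[C@H]2C=C(CO)CC[C@@H]2C(C)C)CO)[C@@H](C(=O)OC[Sn](CCCC)(CCCC)CCCC)[C@@H]1/C=C(\Br)C(=O)OC(C)(C)C
F0 | step 4 | none | none
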